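- Each left-handed product or right-handed product formed uses up one coupling partner, and coupling partner enters this flask from the held gas, so the reckoning weighs supply against draw.

    coupling partner + catalyst + left-handed substrate → catalyst + left-handed product (k1 = 110 M⁻² s⁻¹)
    coupling partner + catalyst + right-handed substrate → catalyst + right-handed product (k2 = 38 M⁻² s⁻¹)
    left-handed substrate ⇌ right-handed substrate (k3 = 5.4 × 10⁻⁴ s⁻¹)
    gas ⇌ coupling partner, rate k4*(csat - [coupling partner]) (k4 = 0.39 s⁻¹, csat = 37 mM)

left-handed substrate 0.67 M; gas 37 mM (held); catalyst 6.7 mM; right-handed substrate 0.67 M; time 1.0 min

- catalyst is single-handed; left-handed substrate and right-handed substrate are mirror images of each other, charged as a racemate, each of them at the stated concentration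
- at the start none of coupling partner is dissolved
- the reaction counts as stopped when no species that holds the left-handed substrate and right-handed substrate together changes by six tenths of a point or more over the second half of the time
- run time (flask): 1.0 min

* which holds at 1.0 min: what has brought the reaction to rest, or that it has not come to rest (no working catalyst is left / all of the left-handed substrate has reacted / forward and back rates have come level / it is still moving)
* how much of the left-handed substrate and right-handed substrate together has reacted by 1.0 min
* how much left-handed product there is at 1.0 min, in percent of the left-handed substrate and right-handed substrate together charged
* how much right-handed substrate there is at 1.0 min, in percent of the left-handed substrate and right-handed substrate together charged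
* amount of left-handed product if the flask were left three thousand times as long, in percent of the left-handed substrate and right-handed substrate together charged

- The draw number, a Damköhler number, is the rate constant at which the charged catalyst and both substrates together take up coupling partner, divided by the transfer coefficient: 1.70. It says how many times the uptake constant of coupling partner stands above its transfer coefficient.
- No coupling partner is dissolved at the start, but transfer alone has a half-life of 1.78 s, far shorter than the run, so after the first seconds [coupling partner] should follow supply and draw, near 13.7 mM.
- Held at its value for the full charge, the number gives a conversion of 40.7%. That is the start of a falling curve, so the mean substrate level lowers the number to 1.36, and the conversion becomes 37.2%.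
- With 37.2% of the substrate reacted by this reckoning, the rest remains to react, so this flask should still be moving.
- One number does not give the split. The selectivity factor 2.89 must be added, and its starting shares give left-handed product 27.6% and right-handed substrate 40.4%. Both should read high, because k1 exceeds k2 and left-handed substrate therefore falls faster, which lowers its share of the uptake.
- Racemisation relaxes slowly against the run and against the 2.69 min that the reckoned mean rate needs for the whole charge, so a very long wait should end near 50.0%.
- The forecast says it is still moving, with conversion 35.8%, left-handed product 25.2%, right-handed substrate 39.1% and, after the long wait, left-handed product 52.4%. Its conversion lies below this reckoning, and its long-wait figure lies above it. On the long wait it holds that “the slow racemisation only moves a few percent of the right-handed substrate over before it is used up”.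
- The simulation's verdict is the same, it is still moving, with conversion 35.8%, left-handed product 25.1%, right-handed substrate 39.1% and, after the long wait, left-handed product 52.3%; the forecast stands within its margins.
- This flask is not at rest: the largest change of a share over the second half of the time was 12 percentage points. Its unequal remainders, 50% of the charged left-handed substrate against 78% of the charged right-handed substrate, belong to a passing stage. At ten times the time, conversion reaches 99.7%, right-handed substrate stands at 0.331%, and left-handed product at 52.3%.
- In the neighbour flask with catalyst at 0.0017 M, the draw number is 0.432, and its mean 0.390 gives a conversion of 18.1%. The computed conversion of that neighbour flask is 17.4%.

The rate constants are made up, and the outcome is calculated.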